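The readings are simulated for an exercise.

Early on, zeta has lost 6.50% of its starting material after 4.00 h and alpha 7.90% after 1.33 h: the run with more second substrate loses it more slowly.

| setting | alpha | beta | zeta | ash | alder | oak |
|---|---|---|---|---|---|---|
| starting material | 20 mM | 20 mM | 20 mM | 20 mM | 20 mM | 20 mM |
| second substrate | 8.1 mM | 14 mM | 25 mM | 10.0 mM | 15.0 mM | 22.0 mM |
| reagent | 21 mM | 21 mM | 21 mM | 21.0 mM | 21.0 mM | 21.0 mM |
| free catalyst | 3 mM | 3 mM | 3 mM | 3.0 mM | 3.0 mM | 3.0 mM |
| remark | run made earlier | run made earlier | run made earlier |  |  |  |
| time |  |  |  | 25 h | 25 h | 25 h |

| run | time / h | over-reaction product / % | catalyst intermediate A / % | starting material / % | target / % | side product / % |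
|---|---|---|---|---|---|---|
| alpha | 1.33 | 0.6 | 3.4 | 92.1 | 2.9 | 1.6 |
| alpha | 3.00 | 1.4 | 3.1 | 84.4 | 6.5 | 8.3 |
| alpha | 8.00 | 2.0 | 3.3 | 58.3 | 7.2 | 24.9 |
| alpha | 20.0 | 2.4 | 0.8 | 29.5 | 5.3 | 54.8 |
| beta | 2.00 | 0.5 | 1.0 | 92.2 | 3.6 | 1.7 |
| beta | 6.00 | 0 | 3.9 | 76.2 | 4.8 | 12.9 |
| beta | 12.0 | 0 | 4.2 | 62.5 | 2.7 | 26.0 |
| beta | 20.0 | 0.5 | 3.0 | 49.2 | 4.0 | 40.4 |
| zeta | 4.00 | 0 | 0.8 | 93.5 | 0.7 | 4.7 |
| zeta | 8.00 | 0 | 2.5 | 87.7 | 0.3 | 8.4 |
| zeta | 12.0 | 0 | 0.3 | 83.8 | 0.4 | 13.1 |
| zeta | 20.0 | 0 | 0.5 | 83.7 | 0 | 14.8 |

(each reading ± 1 percentage point)

- percent here means starting material units held: one side product counts as two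
- candidate steps: starting material + free catalyst <-> catalyst intermediate A; reagent + catalyst intermediate A -> free catalyst + target; second substrate + free catalyst <-> catalyst intermediate B; reagent + catalyst intermediate B -> free catalyst + second product; reagent + free catalyst + target -> free catalyst + over-reaction product; starting material + target -> side product; target + free catalyst <-> isomer of the product + free catalyst

1. which of these there is most of at the end, counted by the starting material in it, ash (side product / starting material / over-reaction product / target / catalyst intermediate A)
2. which of these there is most of at the end, counted by the starting material in it, alder (side product / starting material / over-reaction product / target / catalyst intermediate A)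
3. which of these there is most of at the end, counted by the starting material in it, oak (side product / starting material / over-reaction product / target / catalyst intermediate A)
4. final amount of the leader among these, as a percentage of the starting material charged, in ash
5. final amount of the leader among these, as a percentage of the starting material charged, in alder
6. final amount of the leader among these, as a percentage of the starting material charged, in oak

Two chemists read these runs differently. The clock reader follows what is made: side product keeps climbing, about 2%/h, and alder lies close to beta, so a short extrapolation should do.

The budget keeper, whose reckoning I take as mine, follows the fraction of starting material left. By the candidate steps, each second substrate takes one reagent, and each target takes one reagent and then one more starting material into side product. One reagent therefore removes two starting material. The margin c(reagent) − c(second substrate) then gives a floor, the fraction left once the margin is used: 1 − 2 × margin / c(starting material). For alder the margin is 6.00 mM and the floor 40.0%. This floor is above zero, so by this count reagent is the limiting reagent for alder's starting material.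

The excess above the floor is reagent still to be used, so I let it decay roughly pseudo-first-order. Beta's floor is 30.0%, and its excess falls from 33 percentage points to 19 points between 12.0 h and 20.0 h, which reads as 0.0658 h⁻¹. Starting alder from beta's reading at 12.0 h gives 49.6% of starting material at 25 h. Taking off what beta's last reading holds in target, catalyst intermediate A and over-reaction product leaves about 42.9% of side product. So I put starting material ahead in alder.

The clock reader answers with ash, whose floor of −10.0% lies below zero, so the budget gives no stop there. For oak the margin is −1.00 mM, and the sum means nothing.

The forecast, the clock reader's, gives side product at 61% in ash, side product at 46% in alder and starting material at 74% in oak. On alder it says: “This is a close call, leaning to side product.” There my reckoning differs.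

The simulation gives side product at 57.4% in ash, starting material at 51.6% in alder, against 41.4% of side product, and starting material at 77.8% in oak.

    starting material + free catalyst ⇌ catalyst intermediate A (K = 28.0 M⁻¹, k = 0.0480 M⁻¹ s⁻¹)
    reagent + catalyst intermediate A → free catalyst + target (k = 0.0240 M⁻¹ s⁻¹)
    second substrate + free catalyst ⇌ catalyst intermediate B (K = 1800 M⁻¹, k = 0.150 M⁻¹ s⁻¹)
    reagent + catalyst intermediate B → free catalyst + second product (k = 0.0220 M⁻¹ s⁻¹)
    reagent + free catalyst + target → free catalyst + over-reaction product (k = 0.500 M⁻² s⁻¹)
    starting material + target → side product (k = 0.00520 M⁻¹ s⁻¹)
    target + free catalyst ⇌ isomer of the product + free catalyst, rate k7*[free catalyst]*[target] forward; the back reaction follows from the equilibrium constant (K = 0.460, k = 0.00430 M⁻¹ s⁻¹)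

The forecast's alder value is 5.6 points low and its leader wrong, while in ash, the flask below zero, its 61% holds within the tolerance. In ash, with the other concentrations as charged, target has a half-life of 1.9 h by the step with starting material, against 15 h by the forward isomerisation. Ash ends with 57.4% of side product and 2.12% of isomer of the product. Alder stands 12 points above its floor at 25 h, and at 250 h it holds 39.6%.

The neighbour with 6.0 mM of second substrate has a floor of −50.0%, so the budget gives it no stop. It ends with 19.1% of starting material and 20.2% of its reagent.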